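**Retrosynthetic overview**
1. Feature: on ring B, the formyl carbon C20 (on quaternary C10) and the first side-chain carbon C11 (on C9) are cis one-carbon branches on neighbouring carbons, next to the methylene-bearing C8. Joined end to end, they are a cyclobutene fused to C9–C10 of an 8-oxodecalin.
2. Key disconnection: the cyclobutene goes back to acetylene and a bicyclic enone ester (C8=O, C9=C10, C4–H ester) by [2+2] photocycloaddition. This makes C10–C20 and C9–C11 and sets C10 and C9 from C5.
3. Rings A and B come from 6-methoxy-1-tetralone. C19 is added by carbonylation, C4 is set by asymmetric hydrogenation, and C5 is set from C4 by Birch reduction and acid conjugation.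
4. After the key step: C4 is methylated anti to C20, then ozonolysis–reduction follows and a temporary C19–C20 δ-lactone tells C20 from C11. C11 becomes a vinyl group, and the lactone is reopened and C20 silylated before the base-labile butenolide is coupled on (B-alkyl Suzuki, C12–C13).
5. Last: C8 ketal → ketone → methylene, then C20 alcohol → aldehyde. Ring order: A/B (bought), cyclobutene (made, cleaved), δ-lactone (made, opened), butenolide (brought in whole).

Key step: step 6

Numbering: labdane numbering throughout. Ring A = C1–C5 and C10; ring B = C5–C10. C19 is the ester carbon on C4, C20 sits on C10, C11–C12 is the chain on C9, C13–C16 is the butenolide, and C17 is the methylene on C8. α is the face of H5; β is the face of C20.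
Assumption: one enantiomer of Ru(OAc)2(BINAP) is taken to give the (R)-acid, by analogy with 2-arylacrylic acids. For this cyclic substrate, the sense of induction is to be established on the first run.

**Step 1**
Reactants: 1 6-methoxy-1-tetralone
Product: 2 6-methoxy-3,4-dihydronaphthalen-1-yl trifluoromethanesulfonate
Conditions: Tf2O, 2,6-di-tert-butyl-4-methylpyridine, CH2Cl2, 0 °C → rt
Reagents that add atoms: triflic anhydride, O=S(=O)(OS(=O)(=O)C(F)(F)F)C(F)(F)F
Why: Enol triflate formation by O-sulfonylation of the ketone, which can enolise on one side only, so a single alkene isomer should form.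

**Step 2**
Reactants: 2 enol triflate
Product: 3 6-methoxy-3,4-dihydronaphthalene-1-carboxylic acid
Conditions: Pd(OAc)2 (cat.), dppp, CO (1 atm), Et3N, DMF/H2O, 60 °C; 1 M HCl work-up
Reagents that add atoms: carbon monoxide, [C-]#[O+]; water, O
Why: Palladium-catalysed hydroxycarbonylation of a vinyl triflate (oxidative addition to zerovalent palladium, CO insertion, hydrolysis of the acyl complex) installs C19 on C4.

**Step 3**
Reactants: 3 unsaturated acid
Product: 4 (R)-6-methoxy-1,2,3,4-tetrahydronaphthalene-1-carboxylic acid
Conditions: Ru(OAc)2(BINAP) (cat., the antipode that furnishes the (R)-acid), H2 (100 atm), MeOH, rt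
Reagents that add atoms: none
Why: Noyori asymmetric hydrogenation of an α-aryl α,β-unsaturated acid; the carboxylate binds ruthenium and the chiral diphosphine selects the alkene face, which sets C4 (R), and recrystallisation of the acid can raise the optical purity.

**Step 4**
Reactants: 4 (R)-tetralin acid
Product: 7 (1R,8aS)-6-oxo-1,2,3,4,6,7,8,8a-octahydronaphthalene-1-carboxylic acid (trans enone acid; CO2H 4α equatorial; H4β; H5α), via dihydroanisole acid 5 (not isolated), via β,γ-enone acid 6 (not isolated)
Conditions: Li, NH3(l)/THF/t-BuOH, –78 → –33 °C; NH4Cl; then 3 M HCl, THF, 50 °C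
Reagents that add atoms: water, O
Why: Birch reduction of the anisole ring (t-BuOH keeps the medium free of amide base, so C4–H is not removed), then enol ether hydrolysis and acid-catalysed conjugation through the dienol; protonation at C5 is reversible, so C5 settles under thermodynamic control with the C4 carboxyl equatorial (H4/H5 trans-diaxial), acid does not touch C4, and the minor C5 epimer is removed at the ester stage and can be re-equilibrated.

**Step 5**
Reactants: 7 trans enone acid
Product: 8 methyl (1R,8aS)-6-oxo-1,2,3,4,6,7,8,8a-octahydronaphthalene-1-carboxylate (trans enone ester; C8=O; C9=C10)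
Conditions: MeI, K2CO3, DMF, rt; chromatography
Reagents that add atoms: iodomethane, CI
Why: SN2 O-alkylation of the carboxylate, under a base too weak to enolise the ester, so C4 and with it the absolute configuration is kept.

**Step 6**
Reactants: 8 trans enone ester; 9 acetylene
Product: 10 cyclobutene-fused trans-decalone (methyl 8-oxo-9β,10β-etheno-decalin-4α-carboxylate; C20=C11 bridge on the β face; H5α; H9α; H4β)
Conditions: hν (medium-pressure Hg lamp, uranium-glass filter, λ > 340 nm), acetone saturated with acetylene, –70 °C, stopped before full conversion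
Reagents that add atoms: acetylene (9), C#C
Why: Excitation of the enone and intersystem crossing give the twisted triplet, which adds acetylene stepwise: a first C–C bond gives a triplet 1,4-diradical and, after spin inversion, radical recombination forms the second bond. The closest known reaction type is the enone–alkyne [2+2] photocycloaddition, practised with acetylene itself on cyclohexenones, octalones and steroidal enones. The one new ring, the cyclobutene C9–C10–C20=C11, is closed by this diradical collapse and can only be cis-fused to ring B, because a trans-fused bicyclo[4.2.0]octene is too strained. C10 is controlled by C5, since in the relaxed triplet C10 pyramidalises toward the chair trans-decalin shape and takes up C20 axially on the face opposite H5; C9 is controlled by C10 through the four-membered ring, which places C11 on the same β face and H9 on the α face. No regiochemistry arises because acetylene is symmetric, and the equatorial ester at C4 lies away from the reacting face. The selectivity to be secured is survival of the product, a β,γ-unsaturated ketone prone to photochemical 1,3-acyl shift, so only light absorbed by the enone tail is admitted, the acetylene concentration is kept high by the low temperature, and irradiation is ended early with recycling of 8.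

**Step 7**
Reactants: 10 cyclobutene ketone
Product: 11 8,8-ethylenedioxy ketal of 10
Conditions: TMSOCH2CH2OTMS, TMSOTf (cat.), CH2Cl2, –78 → –20 °C
Reagents that add atoms: 1,2-bis(trimethylsilyloxy)ethane, C[Si](C)(C)OCCO[Si](C)(C)C
Why: Noyori ketalisation runs aprotically at low temperature and so avoids the acid-catalysed 1,2-acyl shift (Cargill rearrangement) that hot protic acid would bring about in this β,γ-unsaturated ketone.

**Step 8**
Reactants: 11 cyclobutene ketal ester
Product: 13 4α-methyl-4β-methoxycarbonyl cyclobutene ketal, via lithium enolate 12 (not isolated)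
Conditions: LiN(iPr)2, THF, –78 °C; MeI, DMPU, –78 → –20 °C
Reagents that add atoms: iodomethane, CI
Why: Alkylation of an exocyclic ester enolate; the β face of C4 is screened by the 1,3-diaxial C20, so MeI enters from the equatorial α side and leaves the ester axial (β), which sets C4 as in podocarpate-type alkylations.

**Step 9**
Reactants: 13 methylated cyclobutene ketal
Product: 16 ketal lactone alcohol (C19(=O)–O–C20 δ-lactone on the β face; C9β-CH2OH; 4α-CH3; H5α; H9α), via dialdehyde 14 (not isolated), via diol 15 (not isolated)
Conditions: O3, CH2Cl2, –78 °C; Me2S, –78 °C → rt; MeOH, NaBH4, 0 °C; crude diol, DBU (cat.), toluene, 60 °C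
Reagents that add atoms: ozone, [O-][O+]=O
Why: Ozonolysis of the only alkene unmasks C20 and C11 as aldehydes and borohydride reduces both; the C20 hydroxyl lies 1,3-diaxial to the C19 ester and closes the δ-lactone by transesterification, whereas C11–OH can reach no ester, so the two arms are told apart without touching a stereocentre.

**Step 10**
Reactants: 16 lactone alcohol
Product: 17 ketal lactone aldehyde (C9β-CHO)
Conditions: Dess–Martin periodinane, CH2Cl2, 0 °C → rt
Reagents that add atoms: none
Why: Dess–Martin oxidation under near-neutral conditions spares the ketal and gives the aldehyde with its equatorial, thermodynamically preferred C9 configuration.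

**Step 11**
Reactants: 17 lactone aldehyde
Product: 18 ketal lactone with C9β-vinyl group (C11=C12)
Conditions: Ph3PCH3Br, KN(SiMe3)2, THF, 0 °C; then 17, –78 → 0 °C
Reagents that add atoms: methyltriphenylphosphonium bromide, C[P+](c1ccccc1)(c1ccccc1)c1ccccc1.[Br-]
Why: Wittig methylenation brings in C12; addition of the unstabilised ylide to the aldehyde at low temperature outruns enolisation at C9, and the lactone carbonyl on quaternary C4 is too hindered to compete.

**Step 12**
Reactants: 18 vinyl lactone
Product: 20 methyl 20-hydroxy ester (C10β-CH2OH; C4β-CO2Me; C9β-vinyl; C8 ketal), via potassium carboxylate 19 (not isolated)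
Conditions: KOH (1.1 equiv), MeOH/H2O, 70 °C; evaporate to dryness; MeI, DMF, 0 °C → rt; used at once
Reagents that add atoms: potassium hydroxide, [K+].[OH-]; iodomethane, CI
Why: Saponification of the lactone followed by SN2 O-methylation of the carboxylate, which works for hindered acids because the new bond forms at oxygen away from C4; the lactone is opened here, while only base-stable groups are present, because the later butenolide would not survive hydroxide.

**Step 13**
Reactants: 20 hydroxy ester
Product: 21 C20 tert-butyldimethylsilyl ether of 20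
Conditions: TBSOTf, 2,6-lutidine, CH2Cl2, –78 → 0 °C
Reagents that add atoms: tert-butyldimethylsilyl triflate, CC(C)(C)[Si](C)(C)OS(=O)(=O)C(F)(F)F
Why: Silylation with the silyl triflate is fast even at a neopentyl hydroxyl and needs no alkoxide, so re-closure of the lactone gets no chance; ketals tolerate this reagent pair.

**Step 14**
Reactants: 21 silyl ether with C9β-vinyl group; 22 3-bromofuran-2(5H)-one
Product: 24 ketal silyl ether carrying the complete C11–C12 chain and the α-linked butenolide, via alkylborane 23 (not isolated)
Conditions: 9-BBN-H, THF, rt → 40 °C; then 22, PdCl2(dppf) (cat.), AsPh3, Cs2CO3, DMF/H2O, rt → 45 °C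
Reagents that add atoms: 3-bromofuran-2(5H)-one (22), O=C1OCC=C1Br
Why: Anti-Markovnikov hydroboration of the only alkene and B-alkyl Suzuki–Miyaura coupling, a reaction type known for α-halo enones and 3-bromofuranones, form C12–C13 and deliver the butenolide with its double bond already in place.

**Step 15**
Reactants: 24 ketal
Product: 25 8-ketone (C20 OTBS; C19 methyl ester; butenolide side chain)
Conditions: PPTS, acetone/H2O, 55 °C
Reagents that add atoms: water, O
Why: Mild acid hydrolysis of the dioxolane; the hindered neopentyl silyl ether, the ester and the butenolide tolerate it, and the equatorial C9 side chain is the stable epimer next to the ketone.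

**Step 16**
Reactants: 25 ketone
Product: 26 8(17)-methylene compound (C20 OTBS)
Conditions: Zn, CH2Br2, TiCl4 (reagent pre-aged in THF), CH2Cl2, 0 °C → rt
Reagents that add atoms: dibromomethane, BrCBr
Why: Lombardo methylenation; the zinc–titanium gem-dimetallic reagent is non-basic and reacts with ketones but not esters or lactones, so it neither epimerises C9 nor deprotonates or attacks the butenolide as a phosphorus ylide would.

**Step 17**
Reactants: 26 silyl ether
Product: 27 methyl 20-hydroxylabda-8(17),13-dien-16,15-olid-19-oate
Conditions: HF·pyridine, pyridine/THF, 0 °C; crude product used at once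
Reagents that add atoms: none
Why: Fluoride-driven desilylation in a buffered, weakly acidic medium avoids the alkoxide that a basic fluoride source would give, which protects the butenolide and keeps transesterification onto C19 slow.

**Step 18**
Reactants: 27 C20 alcohol
Product: 28 methyl 20-oxolabda-8(17),13-dien-16,15-olid-19-oate (CNP0175906.1)
Conditions: Dess–Martin periodinane, CH2Cl2, 0 °C → rt
Reagents that add atoms: none
Why: Dess–Martin oxidation turns the neopentyl primary alcohol into the aldehyde under neutral conditions; C10 carries no hydrogen, so nothing can epimerise, and the alkene, ester and butenolide are inert.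

**Compound list**
1 | 6-methoxy-1-tetralone | COc1ccc2C(=O)CCCc2c1 | starting material
2 | 6-methoxy-3,4-dihydronaphthalen-1-yl triflate | COc1ccc2C(OS(=O)(=O)C(F)(F)F)=CCCc2c1 | intermediate
3 | 6-methoxy-3,4-dihydronaphthalene-1-carboxylic acid | COc1ccc2C(C(=O)O)=CCCc2c1 | intermediate
4 | (R)-6-methoxy-1,2,3,4-tetrahydronaphthalene-1-carboxylic acid | COc1ccc2c(c1)CCC[C@H]2C(=O)O | intermediate
5 | (R)-6-methoxy-1,2,3,4,5,8-hexahydronaphthalene-1-carboxylic acid | COC1=CCC2=C(C1)CCC[C@H]2C(=O)O | intermediate (not isolated)
6 | (R)-6-oxo-1,2,3,4,5,6,7,8-octahydronaphthalene-1-carboxylic acid | O=C1CCC2=C(C1)CCC[C@H]2C(=O)O | intermediate (not isolated)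
7 | (1R,8aS)-6-oxo-1,2,3,4,6,7,8,8a-octahydronaphthalene-1-carboxylic acid | O=C1C=C2CCC[C@@H](C(=O)O)[C@@H]2CC1 | intermediate
8 | methyl (1R,8aS)-6-oxo-1,2,3,4,6,7,8,8a-octahydronaphthalene-1-carboxylate | O=C1C=C2CCC[C@@H](C(=O)OC)[C@@H]2CC1 | intermediate (key-step precursor)
9 | acetylene | C#C | starting material
10 | cyclobutene-fused trans-decalone ester | O=C1CC[C@@H]2[C@]3(C=C[C@@H]13)CCC[C@H]2C(=O)OC | intermediate (key-step product)
11 | 8,8-ethylenedioxy ketal of 10 | O1CCOC12CC[C@@H]3[C@]4(C=C[C@@H]24)CCC[C@H]3C(=O)OC | intermediate
12 | lithium ester enolate of 11 (C4=C19) | O1CCOC12CC[C@@H]3[C@]4(C=C[C@@H]24)CCCC3=C(OC)[O-].[Li+] | intermediate (not isolated)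
13 | 4α-methyl-4β-methoxycarbonyl cyclobutene ketal | O1CCOC12CC[C@@H]3[C@]4(C=C[C@@H]24)CCC[C@]3(C)C(=O)OC | intermediate
14 | C11/C20 dialdehyde ketal ester | O1CCOC12CC[C@@H]3[C@](C=O)(CCC[C@]3(C)C(=O)OC)[C@H]2C=O | intermediate (not isolated)
15 | C11/C20 diol ketal ester | O1CCOC12CC[C@@H]3[C@](CO)(CCC[C@]3(C)C(=O)OC)[C@H]2CO | intermediate (not isolated)
16 | ketal 19,20-δ-lactone with C9β-CH2OH | O1CCOC12CC[C@@H]3[C@@]4(COC(=O)[C@@]3(C)CCC4)[C@H]2CO | intermediate
17 | ketal 19,20-δ-lactone with C9β-CHO | O1CCOC12CC[C@@H]3[C@@]4(COC(=O)[C@@]3(C)CCC4)[C@H]2C=O | intermediate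
18 | ketal 19,20-δ-lactone with C9β-vinyl | O1CCOC12CC[C@@H]3[C@@]4(COC(=O)[C@@]3(C)CCC4)[C@H]2C=C | intermediate
19 | potassium 20-hydroxy-19-carboxylate | O1CCOC12CC[C@@H]3[C@](CO)(CCC[C@]3(C)C(=O)[O-])[C@H]2C=C.[K+] | intermediate (not isolated)
20 | methyl 20-hydroxy ester (vinyl, ketal) | O1CCOC12CC[C@@H]3[C@](CO)(CCC[C@]3(C)C(=O)OC)[C@H]2C=C | intermediate
21 | C20 TBS ether of 20 | O1CCOC12CC[C@@H]3[C@](CO[Si](C)(C)C(C)(C)C)(CCC[C@]3(C)C(=O)OC)[C@H]2C=C | intermediate
22 | 3-bromofuran-2(5H)-one | O=C1OCC=C1Br | starting material
23 | C12 B-alkyl-9-borabicyclo[3.3.1]nonane | O1CCOC12CC[C@@H]3[C@](CO[Si](C)(C)C(C)(C)C)(CCC[C@]3(C)C(=O)OC)[C@H]2CCB4C5CCCC4CCC5 | intermediate (not isolated)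
24 | butenolide ketal TBS ether | O1CCOC12CC[C@@H]3[C@](CO[Si](C)(C)C(C)(C)C)(CCC[C@]3(C)C(=O)OC)[C@H]2CCC4=CCOC4=O | intermediate
25 | 8-ketone TBS ether | O=C1CC[C@@H]2[C@](CO[Si](C)(C)C(C)(C)C)(CCC[C@]2(C)C(=O)OC)[C@H]1CCC1=CCOC1=O | intermediate
26 | 8(17)-methylene TBS ether | C=C1CC[C@@H]2[C@](CO[Si](C)(C)C(C)(C)C)(CCC[C@]2(C)C(=O)OC)[C@H]1CCC1=CCOC1=O | intermediate
27 | methyl 20-hydroxylabda-8(17),13-dien-16,15-olid-19-oate | C=C1CC[C@@H]2[C@](CO)(CCC[C@]2(C)C(=O)OC)[C@H]1CCC1=CCOC1=O | intermediate
28 | methyl 20-oxolabda-8(17),13-dien-16,15-olid-19-oate (CNP0175906.1) | C=C1CC[C@@H]2[C@](C=O)(CCC[C@]2(C)C(=O)OC)[C@H]1CCC1=CCOC1=O | target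

**Total step count:** 18. **Longest linear sequence:** 18 steps, from 6-methoxy-1-tetralone; acetylene and 3-bromofuran-2(5H)-one are bought.

**Steps most likely to fail**

Step 6 (photocycloaddition).
- What may go wrong: acetylene is a sluggish trap for the triplet enone, so enone dimerisation or photoreduction may compete. Continued irradiation may also consume the adduct by 1,3-acyl shift.
- The fallback sets out from 8 and comes back at 11.
- It replaces acetylene by a more reactive alkene whose adduct has no β,γ-double bond while light is on.
- Irradiation of 8 with excess 1,2-dichloroethylene (Pyrex, CH2Cl2) should give the dichlorocyclobutane ketone F1, as a mixture of chloride epimers with the same C9/C10 sense.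
- Ketalisation as in step 7 should give the dichloro ketal F2.
- Reductive 1,2-elimination with activated Zn in refluxing EtOH, which spares the ester, should give 11.

Step 12 (lactone opening and trapping).
- What may go wrong: slow hydrolysis of the hindered bridged lactone, and back-closure of the hydroxy ester during methylation or work-up, before it can be silylated.
- The fallback sets out from 13 and comes back at 21.
- It avoids both the lactone and any free C20 hydroxyl, and tells the two arms apart by steric hindrance instead.
- Ozonolysis of 13 with Me2S work-up and isolation of 14 comes first.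
- One equivalent of Ph3P=CH2 at –78 °C should react at the less hindered C11 aldehyde and give the vinyl aldehyde F3.
- Copper hydride-catalysed hydrosilylation of the remaining neopentyl aldehyde (Cu(OAc)2, 1,2-bis(diphenylphosphino)benzene, t-BuMe2SiH, toluene) should give the silyl ether 21 directly.

Step 14 (B-alkyl Suzuki coupling).
- What may go wrong: base-induced decay of the bromobutenolide, protodeboronation, or slow transmetalation of the crowded alkylborane.
- The fallback sets out from 21 and comes back at 24.
- It builds the butenolide by enolate alkylation and sulfoxide elimination.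
- Hydroboration to 23 with oxidative work-up (H2O2, NaOH) should give the C12 alcohol F4.
- I2, PPh3 and imidazole should give the C12 iodide F5.
- Alkylation of the lithium enolate of commercial 3-(phenylsulfanyl)dihydrofuran-2(3H)-one (LiN(iPr)2, THF/DMPU) should give the α-phenylsulfanyl lactone F6, as a mixture at C13.
- One equivalent of mCPBA at –78 °C should give the sulfoxide F7. No alkene is present at this stage.
- Thermal syn elimination in refluxing toluene should give 24.

**Further compounds**
F1 | step 6 | dichlorocyclobutane ketone (C11 and C20 chlorides, epimer mixture) | O=C1CC[C@@H]2[C@]3(C(Cl)C(Cl)[C@@H]13)CCC[C@H]2C(=O)OC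
F2 | step 6 | dichloro ketal | O1CCOC12CC[C@@H]3[C@]4(C(Cl)C(Cl)[C@@H]24)CCC[C@H]3C(=O)OC
F3 | step 12 | vinyl aldehyde (C9β-vinyl, C10β-CHO, ketal, methyl ester) | O1CCOC12CC[C@@H]3[C@](C=O)(CCC[C@]3(C)C(=O)OC)[C@H]2C=C
F4 | step 14 | C12 alcohol | O1CCOC12CC[C@@H]3[C@](CO[Si](C)(C)C(C)(C)C)(CCC[C@]3(C)C(=O)OC)[C@H]2CCO
F5 | step 14 | C12 iodide | O1CCOC12CC[C@@H]3[C@](CO[Si](C)(C)C(C)(C)C)(CCC[C@]3(C)C(=O)OC)[C@H]2CCI
F6 | step 14 | α-phenylsulfanyl lactone (C13 epimer mixture) | O1CCOC12CC[C@@H]3[C@](CO[Si](C)(C)C(C)(C)C)(CCC[C@]3(C)C(=O)OC)[C@H]2CCC4(Sc5ccccc5)CCOC4=O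
F7 | step 14 | sulfoxide of F6 | O1CCOC12CC[C@@H]3[C@](CO[Si](C)(C)C(C)(C)C)(CCC[C@]3(C)C(=O)OC)[C@H]2CCC4(S(=O)c5ccccc5)CCOC4=O
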